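**Plan**

1. The retrosynthesis cuts the upper interflavan bond C4(top)–C8(middle) first, then the lower one C4(middle)–C8(bottom). This leaves a de novo epiafzelechin C4 electrophile and two units of (−)-epicatechin.
2. The top unit is opened at O1–C8a (ring C) and C4a–C5 (ring A) in one operation, back to the chain ArCH(O1)–C3–C4–C4a–C8a(=O)–C8–dioxinone (C7, C6, C5). The chain is cut at C8–C8a (acylation), C4=C4a (cross-metathesis) and C2–C3 (alkoxyallylboration).
3. Enabling feature: ring A of the top unit (C4a, C5, C6, C7, C8, C8a) is a phloroglucinol with oxygen on the alternate carbons C5, C7 and C8a, the pattern of a folded triketide, and O1 on C2 stands 1,5 to C8a. Capture of the C8a carbonyl by O1 closes ring C and leaves C-acylation of C4a by C5 as the only six-membered way to close ring A.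
4. Forward: open chain; rings C and A of the top unit together; benzylation and C4 activation. Separately the benzylated epicatechin dimer (middle and bottom units). Then the top interflavan bond and global hydrogenolysis.
5. Stereochemistry: C2 and C3 of the top unit come from a reagent-controlled syn-selective alkoxyallylboration. C2 and C3 of the middle and bottom units come from (−)-epicatechin. Both C4 centres come from attack on the flavan C4 cation anti to the C3 hydroxyl (3,4-trans, 4β).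

Key step: step 6

Remark: allyl methoxymethyl ether is taken as purchased (otherwise one step from allyl alcohol and chloromethyl methyl ether), and the (Z)-γ-alkoxyallylborane from (−)-Ipc2BOMe is taken to attack the si face of the aldehyde as the parent allylborane does; if the opposite sense is found, (+)-Ipc2BOMe is used.

**Route**

Step 1
Reactants: 1 4-(benzyloxy)benzaldehyde; 2 allyl methoxymethyl ether
Product: 5 (1R,2R)-1-[4-(benzyloxy)phenyl]-2-(methoxymethoxy)but-3-en-1-ol, via allyllithium 3 (not isolated), via allylborane 4 (not isolated)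
Conditions: 2, s-BuLi, THF, −78 °C; (−)-Ipc2BOMe, −78 °C; BF3·OEt2; then 1, −78 to 23 °C; NaOH, H2O2
Reagents that add atoms: none
Why: Brown-type asymmetric γ-alkoxyallylboration, in which the (Z)-allylborane reacts through a closed chair transition state so that its Z geometry gives the syn (1R,2R) pair, and the isopinocampheyl groups of the (+)-α-pinene series direct the si-face attack that fixes the later C2 and C3 of the top unit.

Step 2
Reactants: 5 (1R,2R)-1-[4-(benzyloxy)phenyl]-2-(methoxymethoxy)but-3-en-1-ol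
Product: 6 triethyl{[(1R,2R)-1-[4-(benzyloxy)phenyl]-2-(methoxymethoxy)but-3-en-1-yl]oxy}silane
Conditions: TESCl, imidazole, DMF, 0 to 23 °C
Reagents that add atoms: chlorotriethylsilane, CC[Si](Cl)(CC)CC
Why: Standard silylation of the secondary benzylic alcohol keeps O1 masked so that it cannot lactonise or add to C8a before the key step.

Step 3
Reactants: 6 triethyl{[(1R,2R)-1-[4-(benzyloxy)phenyl]-2-(methoxymethoxy)but-3-en-1-yl]oxy}silane; 7 N-methoxy-N-methylprop-2-enamide
Product: 8 (2E,4R,5R)-5-[4-(benzyloxy)phenyl]-N-methoxy-4-(methoxymethoxy)-N-methyl-5-[(triethylsilyl)oxy]pent-2-enamide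
Conditions: second-generation Hoveyda–Grubbs catalyst (5 mol %), 7 (3 equiv), CH2Cl2, 40 °C
Reagents that add atoms: none
Why: Olefin cross-metathesis between a slowly homodimerising allylic ether and an electron-poor acrylamide should give the E enamide and installs C4a and the C8a carbonyl in one step.

Step 4
Reactants: 8 (2E,4R,5R)-5-[4-(benzyloxy)phenyl]-N-methoxy-4-(methoxymethoxy)-N-methyl-5-[(triethylsilyl)oxy]pent-2-enamide
Product: 9 (4R,5R)-5-[4-(benzyloxy)phenyl]-N-methoxy-4-(methoxymethoxy)-N-methyl-5-[(triethylsilyl)oxy]pentanamide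
Conditions: H2 (1 atm), RhCl(PPh3)3 (5 mol %), toluene–EtOH, 23 °C
Reagents that add atoms: none
Why: Homogeneous hydrogenation with RhCl(PPh3)3 saturates the disubstituted conjugated alkene without hydrogenolysis of the aryl benzyl ether or the benzylic C–O bond.

Step 5
Reactants: 9 (4R,5R)-5-[4-(benzyloxy)phenyl]-N-methoxy-4-(methoxymethoxy)-N-methyl-5-[(triethylsilyl)oxy]pentanamide; 10 2,2,6-trimethyl-4H-1,3-dioxin-4-one
Product: 12 6-[(5R,6R)-6-[4-(benzyloxy)phenyl]-5-(methoxymethoxy)-2-oxo-6-[(triethylsilyl)oxy]hexyl]-2,2-dimethyl-4H-1,3-dioxin-4-one, via lithium dienolate 11 (not isolated)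
Conditions: 10 (2.5 equiv), LiN(SiMe3)2 (2.5 equiv), THF, −78 °C; then 9, −78 to −40 °C; aq NH4Cl
Reagents that add atoms: none
Why: γ-Acylation of the lithium dienolate of the dioxinone by a Weinreb amide, whose chelated tetrahedral adduct prevents double addition while the excess dienolate absorbs the acidic proton of the product.

Step 6
Reactants: 12 6-[(5R,6R)-6-[4-(benzyloxy)phenyl]-5-(methoxymethoxy)-2-oxo-6-[(triethylsilyl)oxy]hexyl]-2,2-dimethyl-4H-1,3-dioxin-4-one
Product: 17 (2R,3R)-2-[4-(benzyloxy)phenyl]-3-(methoxymethoxy)chromane-5,7-diol, via hydroxy ketone 13 (not isolated), via cyclic enol ether 14 (not isolated), via acylketene 15 (not isolated), via dienone 16 (not isolated)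
Conditions: PPTS (0.3 equiv), MeOH–CH2Cl2, 23 °C; evaporate; toluene, 4 Å MS, 60 °C; then Et3N (1 equiv), toluene (0.005 M), 110 °C
Reagents that add atoms: none
Why: Proposed new method: methanolysis of the silyl ether frees O1 on C2, which adds to the C8a ketone (6-exo-trig, six-membered hemiketal) and loses water to the cyclic enol ether 14 (in equilibrium with its exocyclic conjugated tautomer), so that ring C is closed by the O1–C8a bond before the dioxinone is opened. At 110 °C the dioxinone loses acetone by retro-[4+2] reaction to the acylketene 15, whose ketene carbon C5 is attacked by the enol-ether carbon C4a (six-membered C-acylation, equivalent to a 6π electrocyclisation of the dienol–ketene tautomer), and the dienone 16 enolises to the phloroglucinol ring A. The closest known reaction types are the thermolysis of keto-dioxinones through acylketenes to 4-hydroxy-2-pyranones or resorcylates, the Danheiser benzannulation (dienylketene electrocyclisation) and the acid-catalysed closure of hydroxy-β-dicarbonyl compounds to cyclic vinylogous esters. No new stereocentre is formed, and C2 and C3 are carried through because neither C–O bond at these carbons is broken. The selectivity needed is C-acylation at C4a in place of O-acylation to a pyranone; it is secured by O1 having replaced the C8a carbonyl oxygen, which leaves the C4a–C5 bond as the only six-membered closure open to the ketene, while the MOM ether on C3 ensures that only O1 can reach C8a.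

Step 7
Reactants: 17 (2R,3R)-2-[4-(benzyloxy)phenyl]-3-(methoxymethoxy)chromane-5,7-diol
Product: 18 (2R,3R)-5,7-bis(benzyloxy)-2-[4-(benzyloxy)phenyl]-3-(methoxymethoxy)chromane
Conditions: BnBr (2.4 equiv), K2CO3, DMF, 23 °C
Reagents that add atoms: benzyl bromide, BrCc1ccccc1
Why: Williamson etherification of the two phenols under carbonate conditions, which leave the acetal-protected secondary oxygen untouched.

Step 8
Reactants: 18 (2R,3R)-5,7-bis(benzyloxy)-2-[4-(benzyloxy)phenyl]-3-(methoxymethoxy)chromane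
Product: 19 (2R,3R)-5,7-bis(benzyloxy)-2-[4-(benzyloxy)phenyl]chroman-3-ol (5,7,4'-tri-O-benzyl-(−)-epiafzelechin)
Conditions: HCl (cat.), MeOH–THF, 40 °C
Reagents that add atoms: none
Why: Acid-catalysed transacetalisation removes the MOM group as dimethoxymethane while the aryl benzyl ethers and the C2 and C3 centres are not affected.

Step 9
Reactants: 19 (2R,3R)-5,7-bis(benzyloxy)-2-[4-(benzyloxy)phenyl]chroman-3-ol
Product: 20 (2R,3R,4S)-5,7-bis(benzyloxy)-2-[4-(benzyloxy)phenyl]-4-(2-ethoxyethoxy)chroman-3-ol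
Conditions: DDQ (2 equiv), 2-ethoxyethanol (5 equiv), CH2Cl2, 23 °C
Reagents that add atoms: 2-ethoxyethanol, CCOCCO
Why: DDQ benzylic oxidation, in which hydride abstraction at C4 gives the cation stabilised by the 5,7-dioxygenated ring A and 2-ethoxyethanol traps it anti to the C3 hydroxyl and the C2 aryl group, setting C4 as the 4β (3,4-trans) ether.

Step 10
Reactants: 21 (−)-epicatechin
Product: 22 (2R,3R)-5,7-bis(benzyloxy)-2-[3,4-bis(benzyloxy)phenyl]chroman-3-ol (5,7,3',4'-tetra-O-benzyl-(−)-epicatechin)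
Conditions: BnBr (4.4 equiv), K2CO3, DMF, 0 to 23 °C
Reagents that add atoms: benzyl bromide, BrCc1ccccc1
Why: Williamson etherification of the four phenols of (−)-epicatechin, whose C2 and C3 centres supply the stereochemistry of the middle and bottom units.

Step 11
Reactants: 22 (2R,3R)-5,7-bis(benzyloxy)-2-[3,4-bis(benzyloxy)phenyl]chroman-3-ol
Product: 23 (2R,3R,4S)-5,7-bis(benzyloxy)-2-[3,4-bis(benzyloxy)phenyl]-4-(2-ethoxyethoxy)chroman-3-ol
Conditions: DDQ (2 equiv), 2-ethoxyethanol (5 equiv), CH2Cl2, 23 °C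
Reagents that add atoms: 2-ethoxyethanol, CCOCCO
Why: The same DDQ benzylic oxidation at C4 with trapping of the cation by the alcohol anti to the C3 hydroxyl, giving the 4β ether.

Step 12
Reactants: 23 (2R,3R,4S)-5,7-bis(benzyloxy)-2-[3,4-bis(benzyloxy)phenyl]-4-(2-ethoxyethoxy)chroman-3-ol; 22 (2R,3R)-5,7-bis(benzyloxy)-2-[3,4-bis(benzyloxy)phenyl]chroman-3-ol
Product: 24 5,7,3',4'-tetra-O-benzyl-(−)-epicatechin-(4β→8)-5,7,3',4'-tetra-O-benzyl-(−)-epicatechin (octa-O-benzylprocyanidin B2)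
Conditions: TMSOTf (1 equiv), 22 (4 equiv), CH2Cl2, −78 °C
Reagents that add atoms: none
Why: Lewis-acid-mediated Friedel–Crafts-type interflavan coupling, in which the C4 cation released from 23 is attacked by C8 of 22 anti to the C3 hydroxyl to set the 4β→8 bond, and the excess of 22 suppresses chain growth.

Step 13
Reactants: 20 (2R,3R,4S)-5,7-bis(benzyloxy)-2-[4-(benzyloxy)phenyl]-4-(2-ethoxyethoxy)chroman-3-ol; 24 octa-O-benzylprocyanidin B2
Product: 25 5,7,4'-tri-O-benzyl-(−)-epiafzelechin-(4β→8)-5,7,3',4'-tetra-O-benzyl-(−)-epicatechin-(4β→8)-5,7,3',4'-tetra-O-benzyl-(−)-epicatechin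
Conditions: TMSOTf (1 equiv), 24 (2.5 equiv), CH2Cl2, −78 to −40 °C
Reagents that add atoms: none
Why: The same cation–arene coupling, in which ionisation of 20 and attack by the free C8 of the upper unit of 24 (the most accessible nucleophilic position) anti to the C3 hydroxyl sets C4 of the top unit as 4β (3,4-trans).

Step 14
Reactants: 25 undeca-O-benzyl trimer
Product: 26 (−)-epiafzelechin-(4β→8)-(−)-epicatechin-(4β→8)-(−)-epicatechin (CNP0158921.2)
Conditions: H2 (1 atm), Pd(OH)2/C, THF–MeOH–H2O, 23 °C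
Reagents that add atoms: none
Why: Hydrogenolysis of the eleven aryl benzyl ethers over Pd(OH)2/C under neutral conditions spares the acid-labile interflavan bonds and all stereocentres.

**Compound list**

1 | 4-(benzyloxy)benzaldehyde | O=Cc1ccc(OCc2ccccc2)cc1 | starting material
2 | allyl methoxymethyl ether [3-(methoxymethoxy)prop-1-ene] | C=CCOCOC | starting material
3 | [(Z)-3-(methoxymethoxy)prop-2-en-1-yl]lithium | [Li]C/C=C\OCOC | intermediate (not isolated)
4 | [(Z)-3-(methoxymethoxy)prop-2-en-1-yl]bis(isopinocampheyl)borane, (+)-α-pinene series | COCO/C=C\CB([C@@H]1C[C@@H]2C[C@H]([C@H]1C)C2(C)C)[C@@H]1C[C@@H]2C[C@H]([C@H]1C)C2(C)C | intermediate (not isolated)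
5 | (1R,2R)-1-[4-(benzyloxy)phenyl]-2-(methoxymethoxy)but-3-en-1-ol | c1ccccc1COc1ccc(cc1)[C@@H](O)[C@H](OCOC)C=C | intermediate
6 | triethyl{[(1R,2R)-1-[4-(benzyloxy)phenyl]-2-(methoxymethoxy)but-3-en-1-yl]oxy}silane | c1ccccc1COc1ccc(cc1)[C@@H](O[Si](CC)(CC)CC)[C@H](OCOC)C=C | intermediate
7 | N-methoxy-N-methylprop-2-enamide | C=CC(=O)N(C)OC | starting material
8 | (2E,4R,5R)-5-[4-(benzyloxy)phenyl]-N-methoxy-4-(methoxymethoxy)-N-methyl-5-[(triethylsilyl)oxy]pent-2-enamide | c1ccccc1COc1ccc(cc1)[C@@H](O[Si](CC)(CC)CC)[C@H](OCOC)/C=C/C(=O)N(C)OC | intermediate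
9 | (4R,5R)-5-[4-(benzyloxy)phenyl]-N-methoxy-4-(methoxymethoxy)-N-methyl-5-[(triethylsilyl)oxy]pentanamide | c1ccccc1COc1ccc(cc1)[C@@H](O[Si](CC)(CC)CC)[C@H](OCOC)CCC(=O)N(C)OC | intermediate
10 | 2,2,6-trimethyl-4H-1,3-dioxin-4-one | CC1=CC(=O)OC(C)(C)O1 | starting material
11 | lithium 2,2-dimethyl-6-methylidene-6H-1,3-dioxin-4-olate | [Li+].C=C1C=C([O-])OC(C)(C)O1 | intermediate (not isolated)
12 | 6-[(5R,6R)-6-[4-(benzyloxy)phenyl]-5-(methoxymethoxy)-2-oxo-6-[(triethylsilyl)oxy]hexyl]-2,2-dimethyl-4H-1,3-dioxin-4-one | c1ccccc1COc1ccc(cc1)[C@@H](O[Si](CC)(CC)CC)[C@H](OCOC)CCC(=O)CC1=CC(=O)OC(C)(C)O1 | intermediate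
13 | 6-[(5R,6R)-6-[4-(benzyloxy)phenyl]-6-hydroxy-5-(methoxymethoxy)-2-oxohexyl]-2,2-dimethyl-4H-1,3-dioxin-4-one | c1ccccc1COc1ccc(cc1)[C@@H](O)[C@H](OCOC)CCC(=O)CC1=CC(=O)OC(C)(C)O1 | intermediate (not isolated)
14 | 6-{[(2R,3R)-2-[4-(benzyloxy)phenyl]-3-(methoxymethoxy)-3,4-dihydro-2H-pyran-6-yl]methyl}-2,2-dimethyl-4H-1,3-dioxin-4-one | c1ccccc1COc1ccc(cc1)[C@H]1OC(CC2=CC(=O)OC(C)(C)O2)=CC[C@H]1OCOC | intermediate (not isolated)
15 | 4-[(2R,3R)-2-[4-(benzyloxy)phenyl]-3-(methoxymethoxy)-3,4-dihydro-2H-pyran-6-yl]but-1-ene-1,3-dione | c1ccccc1COc1ccc(cc1)[C@H]1OC(CC(=O)C=C=O)=CC[C@H]1OCOC | intermediate (not isolated)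
16 | (2R,3R)-2-[4-(benzyloxy)phenyl]-7-hydroxy-3-(methoxymethoxy)-2,3,4,4a-tetrahydro-5H-chromen-5-one | c1ccccc1COc1ccc(cc1)[C@H]1OC2=CC(O)=CC(=O)C2C[C@H]1OCOC | intermediate (not isolated)
17 | (2R,3R)-2-[4-(benzyloxy)phenyl]-3-(methoxymethoxy)chromane-5,7-diol | c1ccccc1COc1ccc(cc1)[C@H]1Oc2cc(O)cc(O)c2C[C@H]1OCOC | intermediate
18 | (2R,3R)-5,7-bis(benzyloxy)-2-[4-(benzyloxy)phenyl]-3-(methoxymethoxy)chromane | c1ccccc1COc1ccc(cc1)[C@H]1Oc2cc(OCc3ccccc3)cc(OCc3ccccc3)c2C[C@H]1OCOC | intermediate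
19 | (2R,3R)-5,7-bis(benzyloxy)-2-[4-(benzyloxy)phenyl]chroman-3-ol | c1ccccc1COc1ccc(cc1)[C@H]1Oc2cc(OCc3ccccc3)cc(OCc3ccccc3)c2C[C@H]1O | intermediate
20 | (2R,3R,4S)-5,7-bis(benzyloxy)-2-[4-(benzyloxy)phenyl]-4-(2-ethoxyethoxy)chroman-3-ol | c1ccccc1COc1ccc(cc1)[C@H]1Oc2cc(OCc3ccccc3)cc(OCc3ccccc3)c2[C@H](OCCOCC)[C@H]1O | intermediate
21 | (−)-epicatechin | Oc1ccc(cc1O)[C@H]1Oc2cc(O)cc(O)c2C[C@H]1O | starting material
22 | (2R,3R)-5,7-bis(benzyloxy)-2-[3,4-bis(benzyloxy)phenyl]chroman-3-ol | c1ccccc1COc1ccc(cc1OCc1ccccc1)[C@H]1Oc2cc(OCc3ccccc3)cc(OCc3ccccc3)c2C[C@H]1O | intermediate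
23 | (2R,3R,4S)-5,7-bis(benzyloxy)-2-[3,4-bis(benzyloxy)phenyl]-4-(2-ethoxyethoxy)chroman-3-ol | c1ccccc1COc1ccc(cc1OCc1ccccc1)[C@H]1Oc2cc(OCc3ccccc3)cc(OCc3ccccc3)c2[C@H](OCCOCC)[C@H]1O | intermediate
24 | 5,7,3',4'-tetra-O-benzyl-(−)-epicatechin-(4β→8)-5,7,3',4'-tetra-O-benzyl-(−)-epicatechin | c1ccccc1COc1ccc(cc1OCc1ccccc1)[C@H]1Oc2cc(OCc3ccccc3)cc(OCc3ccccc3)c2[C@H](c2c(OCc3ccccc3)cc(OCc3ccccc3)c3c2O[C@H](c2ccc(OCc4ccccc4)c(OCc4ccccc4)c2)[C@H](O)C3)[C@H]1O | intermediate
25 | 5,7,4'-tri-O-benzyl-(−)-epiafzelechin-(4β→8)-5,7,3',4'-tetra-O-benzyl-(−)-epicatechin-(4β→8)-5,7,3',4'-tetra-O-benzyl-(−)-epicatechin | c5ccccc5COc1ccc([C@H]2Oc3cc(OCc5ccccc5)cc(OCc5ccccc5)c3[C@H](c3c(OCc5ccccc5)cc(OCc5ccccc5)c4c3O[C@H](c3ccc(OCc5ccccc5)c(OCc5ccccc5)c3)[C@H](O)[C@H]4c3c(OCc5ccccc5)cc(OCc5ccccc5)c4c3O[C@H](c3ccc(OCc5ccccc5)c(OCc5ccccc5)c3)[C@H](O)C4)[C@H]2O)cc1 | intermediate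
26 | (−)-epiafzelechin-(4β→8)-(−)-epicatechin-(4β→8)-(−)-epicatechin (CNP0158921.2) | Oc1ccc([C@H]2Oc3cc(O)cc(O)c3[C@H](c3c(O)cc(O)c4c3O[C@H](c3ccc(O)c(O)c3)[C@H](O)[C@H]4c3c(O)cc(O)c4c3O[C@H](c3ccc(O)c(O)c3)[C@H](O)C4)[C@H]2O)cc1 | target

**Step count and risks**

Total step count: 14. Longest linear sequence: 11 steps (steps 1 to 9, 13, 14).

Steps most likely to fail:

1. Step 6 (proposed new method). What may go wrong:
   - O-acylation to a pyranone if the enol ether has not fully formed before the ketene is released.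
   - Interception of the ketene by the water or methanol set free in the first stages.
   - Acetal exchange of the MOM group onto the free O1 under the acid catalyst.
   - Ketene dimerisation.

   Fallback with known chemistry, from 6 back to 18. Ozonolysis of 6 with reductive work-up (O3, CH2Cl2–MeOH, −78 °C; NaBH4) should give (2R,3R)-3-[4-(benzyloxy)phenyl]-2-(methoxymethoxy)-3-[(triethylsilyl)oxy]propan-1-ol F1. This is converted with Tf2O and 2,6-lutidine into (2R,3R)-3-[4-(benzyloxy)phenyl]-2-(methoxymethoxy)-3-[(triethylsilyl)oxy]propyl trifluoromethanesulfonate F2. Ring A is brought in as an electrophile: 1,3,5-trifluorobenzene, benzyl alcohol and NaH give 1,3-bis(benzyloxy)-5-fluorobenzene F3. Lithiation of F3 between fluorine and a benzyloxy group (n-BuLi, THF, −78 °C) and alkylation with F2 should give {(1R,2R)-1-[4-(benzyloxy)phenyl]-3-[2,4-bis(benzyloxy)-6-fluorophenyl]-2-(methoxymethoxy)propoxy}triethylsilane F4. Desilylation (TBAF, THF) gives (1R,2R)-1-[4-(benzyloxy)phenyl]-3-[2,4-bis(benzyloxy)-6-fluorophenyl]-2-(methoxymethoxy)propan-1-ol F5. Its potassium alkoxide (KH, DMF, 80 °C) displaces fluoride in an intramolecular SNAr etherification that forms the same O1–C8a bond with retention at C2 and gives 18. Steps 3 to 7 are replaced.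

2. Step 13. What may go wrong:
   - Attack of the cation at a C6 position of 24 instead of C8 of its upper unit.
   - Further chain growth by self-condensation of 20.
   - Acid-induced cleavage and scrambling of the interflavan bond already present in 24.

   Fallback by orthogonal activation, from 23 back to 25, with the order of bond formation reversed. 23 is treated with 2,6-dimethylbenzenethiol and BF3·OEt2 (CH2Cl2, −78 °C) to give 4β-[(2,6-dimethylphenyl)sulfanyl]-5,7,3',4'-tetra-O-benzyl-(−)-epicatechin F6, whose sulfide is inert to hard Lewis acids. 20 is then coupled with C8 of F6 (BF3·OEt2, −78 °C) to give 5,7,4'-tri-O-benzyl-(−)-epiafzelechin-(4β→8)-4β-[(2,6-dimethylphenyl)sulfanyl]-5,7,3',4'-tetra-O-benzyl-(−)-epicatechin F7. Activation of the sulfide of F7 with N-iodosuccinimide in the presence of 22 forms the lower interflavan bond and gives 25. Step 12 is not needed.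

3. Step 3. What may go wrong:
   - Slow turnover at the hindered allylic ether.
   - Homodimerisation of the acrylamide.
   - Migration of the double bond.

   Fallback from 6 back to 12. Linear-selective hydroformylation of 6 (Rh(acac)(CO)2, BiPhePhos, CO/H2, toluene, 60 °C) should give (4R,5R)-5-[4-(benzyloxy)phenyl]-4-(methoxymethoxy)-5-[(triethylsilyl)oxy]pentanal F8. Vinylogous aldol addition of the lithium dienolate 11 gives 6-[(5R,6R)-6-[4-(benzyloxy)phenyl]-2-hydroxy-5-(methoxymethoxy)-6-[(triethylsilyl)oxy]hexyl]-2,2-dimethyl-4H-1,3-dioxin-4-one F9 as a mixture of carbinol epimers. Dess–Martin oxidation then gives 12. Steps 3 to 5 are replaced.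

Further compounds

F1 | step 6 | (2R,3R)-3-[4-(benzyloxy)phenyl]-2-(methoxymethoxy)-3-[(triethylsilyl)oxy]propan-1-ol | c1ccccc1COc1ccc(cc1)[C@@H](O[Si](CC)(CC)CC)[C@H](OCOC)CO
F2 | step 6 | (2R,3R)-3-[4-(benzyloxy)phenyl]-2-(methoxymethoxy)-3-[(triethylsilyl)oxy]propyl trifluoromethanesulfonate | c1ccccc1COc1ccc(cc1)[C@@H](O[Si](CC)(CC)CC)[C@H](OCOC)COS(=O)(=O)C(F)(F)F
F3 | step 6 | 1,3-bis(benzyloxy)-5-fluorobenzene | Fc1cc(OCc2ccccc2)cc(OCc2ccccc2)c1
F4 | step 6 | {(1R,2R)-1-[4-(benzyloxy)phenyl]-3-[2,4-bis(benzyloxy)-6-fluorophenyl]-2-(methoxymethoxy)propoxy}triethylsilane | c1ccccc1COc1ccc(cc1)[C@@H](O[Si](CC)(CC)CC)[C@H](OCOC)Cc1c(F)cc(OCc2ccccc2)cc1OCc1ccccc1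
F5 | step 6 | (1R,2R)-1-[4-(benzyloxy)phenyl]-3-[2,4-bis(benzyloxy)-6-fluorophenyl]-2-(methoxymethoxy)propan-1-ol | c1ccccc1COc1ccc(cc1)[C@@H](O)[C@H](OCOC)Cc1c(F)cc(OCc2ccccc2)cc1OCc1ccccc1
F6 | step 13 | 4β-[(2,6-dimethylphenyl)sulfanyl]-5,7,3',4'-tetra-O-benzyl-(−)-epicatechin | c1ccccc1COc1ccc(cc1OCc1ccccc1)[C@H]1Oc2cc(OCc3ccccc3)cc(OCc3ccccc3)c2[C@H](Sc2c(C)cccc2C)[C@H]1O
F7 | step 13 | 5,7,4'-tri-O-benzyl-(−)-epiafzelechin-(4β→8)-4β-[(2,6-dimethylphenyl)sulfanyl]-5,7,3',4'-tetra-O-benzyl-(−)-epicatechin | c5ccccc5COc1ccc([C@H]2Oc3cc(OCc5ccccc5)cc(OCc5ccccc5)c3[C@H](c3c(OCc5ccccc5)cc(OCc5ccccc5)c4c3O[C@H](c3ccc(OCc5ccccc5)c(OCc5ccccc5)c3)[C@H](O)[C@H]4Sc3c(C)cccc3C)[C@H]2O)cc1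
F8 | step 3 | (4R,5R)-5-[4-(benzyloxy)phenyl]-4-(methoxymethoxy)-5-[(triethylsilyl)oxy]pentanal | c1ccccc1COc1ccc(cc1)[C@@H](O[Si](CC)(CC)CC)[C@H](OCOC)CCC=O
F9 | step 3 | 6-[(5R,6R)-6-[4-(benzyloxy)phenyl]-2-hydroxy-5-(methoxymethoxy)-6-[(triethylsilyl)oxy]hexyl]-2,2-dimethyl-4H-1,3-dioxin-4-one | c1ccccc1COc1ccc(cc1)[C@@H](O[Si](CC)(CC)CC)[C@H](OCOC)CCC(O)CC1=CC(=O)OC(C)(C)O1
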